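**Retrosynthetic overview**

1. Triene, C9'=C10': last step, Horner–Wadsworth–Emmons union of aldehyde acid 19 (ring plus C1'–C9') with dienylphosphonate 23 (C10'–C16').
2. C3–CH2CO2H bond: peroxycarbenium ion at C3 of a 3-methoxy-1,2-dioxolane plus a silyl ketene thioacetal; this sets C3 relative to C5.
3. Ring formation (the only ring): the 1,2-dioxolane O1–O2–C3–C4–C5 arises by one-atom ring expansion of a 2-methyleneoxetane, O–C(=CH2)–CH2–C(Me)(R). The ring oxygen is exchanged for O–O with inversion at the quaternary carbon, which becomes C5.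
4. Enabling feature: C5 is a fully substituted C–O carbon 1,3 to C3, and C3 without its acetic acid arm is at the ketone oxidation level (β-peroxy ketone = cyclic peroxyketal). C3–C4–C5 therefore map onto C2–C3–C4 of a strained enol ether whose only sp3 C–O bond is at the future C5 and whose exocyclic CH2 becomes the C3 methyl.
5. The methyleneoxetane comes from the β-lactone of an (S)-β-hydroxy acid, made by Sharpless epoxidation and reductive opening of an (E)-allylic alcohol derived from undec-10-yn-1-ol.

Key step: step 8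

Remark: the target is 2-[(3S,5R)-5-[(9E,11E,13E)-hexadeca-9,11,13-trien-1-yl]-3,5-dimethyl-1,2-dioxolan-3-yl]acetic acid; the CH2CO2H group at C3 and the C16 chain at C5 lie on opposite faces of the ring. Ring numbering O1–O2–C3–C4–C5 and side-chain numbering C1'–C16' are used throughout.

**Route**

Step 1
Reactants: 1 undec-10-yn-1-ol
Product: 2 tert-butyl(diphenyl)(undec-10-yn-1-yloxy)silane
Conditions: TBDPSCl, imidazole, DMF, rt
Reagents that add atoms: tert-butyl(chloro)diphenylsilane, CC(C)(C)[Si](Cl)(c1ccccc1)c1ccccc1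
Why: Silylation of the primary alcohol (silyl ether protection) should be clean, and the TBDPS ether is chosen because it has to survive Me3Al, Red-Al, Cp2TiMe2, TMSOTf and TiCl4 before its removal with fluoride.

Step 2
Reactants: 2 tert-butyl(diphenyl)(undec-10-yn-1-yloxy)silane
Product: 5 (2E)-12-{[tert-butyl(diphenyl)silyl]oxy}-3-methyldodec-2-en-1-ol, via alkenylalane 3 (not isolated), via lithium alkenylaluminate 4 (not isolated)
Conditions: Me3Al, Cp2ZrCl2 (0.25 equiv), CH2Cl2, 0 °C to rt; then n-BuLi, THF, −78 °C; (CH2O)n, −78 °C to rt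
Reagents that add atoms: trimethylaluminium, C[Al](C)C; formaldehyde (as paraformaldehyde), C=O
Why: Negishi carboalumination (Cp2ZrCl2-catalysed syn-methylalumination of the terminal alkyne) followed by hydroxymethylation of the alkenyl aluminate with retention should deliver the (E)-trisubstituted allylic alcohol with the geometry that the next step needs.

Step 3
Reactants: 5 (2E)-12-{[tert-butyl(diphenyl)silyl]oxy}-3-methyldodec-2-en-1-ol
Product: 6 [(2S,3S)-3-(9-{[tert-butyl(diphenyl)silyl]oxy}nonyl)-3-methyloxiran-2-yl]methanol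
Conditions: Ti(OiPr)4 (10 mol %), L-(+)-diethyl tartrate (12 mol %), t-BuOOH, 4 Å molecular sieves, CH2Cl2, −20 °C
Reagents that add atoms: tert-butyl hydroperoxide, CC(C)(C)OO
Why: Sharpless asymmetric epoxidation of a geraniol-type (E)-allylic alcohol: with L-(+)-tartrate the oxygen is delivered to the face that gives the (2S,3S)-epoxide, which sets the tertiary C–O centre that later becomes C5 of the target.

Step 4
Reactants: 6 [(2S,3S)-3-(9-{[tert-butyl(diphenyl)silyl]oxy}nonyl)-3-methyloxiran-2-yl]methanol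
Product: 7 (3S)-12-{[tert-butyl(diphenyl)silyl]oxy}-3-methyldodecane-1,3-diol
Conditions: NaAlH2(OCH2CH2OMe)2 (Red-Al), THF, 0 °C to rt
Reagents that add atoms: none
Why: Hydroxyl-directed reductive opening of the 2,3-epoxy alcohol (intramolecular hydride delivery from the alkoxyaluminate to C2) should give the 1,3-diol, and since only the C2–O bond is cleaved the tertiary carbinol keeps its configuration.

Step 5
Reactants: 7 (3S)-12-{[tert-butyl(diphenyl)silyl]oxy}-3-methyldodecane-1,3-diol
Product: 8 (3S)-12-{[tert-butyl(diphenyl)silyl]oxy}-3-hydroxy-3-methyldodecanoic acid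
Conditions: TEMPO (cat.), NaOCl (cat.), NaClO2, MeCN/sodium phosphate buffer (pH 6.7), 35 °C
Reagents that add atoms: sodium chlorite, [Na+].[O-]Cl=O
Why: TEMPO-catalysed oxidation with NaClO2 as terminal oxidant converts the primary alcohol into the acid via the aldehyde under buffered conditions, while the tertiary alcohol cannot be oxidised and the silyl ether is inert.

Step 6
Reactants: 8 (3S)-12-{[tert-butyl(diphenyl)silyl]oxy}-3-hydroxy-3-methyldodecanoic acid
Product: 9 (4S)-4-(9-{[tert-butyl(diphenyl)silyl]oxy}nonyl)-4-methyloxetan-2-one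
Conditions: PhSO2Cl, pyridine, 0 °C
Reagents that add atoms: none
Why: β-Lactonisation by carboxyl activation (mixed carboxylic–sulfonic anhydride, 4-exo-trig attack of the tertiary hydroxyl on the acyl carbon) leaves the C–O bond of the stereocentre intact, so the configuration is retained.

Step 7
Reactants: 9 (4S)-4-(9-{[tert-butyl(diphenyl)silyl]oxy}nonyl)-4-methyloxetan-2-one
Product: 10 (2S)-2-(9-{[tert-butyl(diphenyl)silyl]oxy}nonyl)-2-methyl-4-methylideneoxetane
Conditions: Cp2TiMe2, toluene, 75 °C, dark; purification on base-washed alumina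
Reagents that add atoms: dimethyltitanocene, [CH3-].[CH3-].[Ti+4].c1cc[cH-]c1.c1cc[cH-]c1
Why: Petasis methylenation of the lactone carbonyl (a known route from β-lactones to 2-methyleneoxetanes) works under neutral conditions that the acid-labile enol ether product and the stereocentre tolerate.

Step 8
Reactants: 10 (2S)-2-(9-{[tert-butyl(diphenyl)silyl]oxy}nonyl)-2-methyl-4-methylideneoxetane
Product: 13 (5R)-5-(9-{[tert-butyl(diphenyl)silyl]oxy}nonyl)-3-methoxy-3,5-dimethyl-1,2-dioxolane (both C3 epimers), via silylperoxy enol silane 11 (not isolated), via hydroperoxy ketone 12 (not isolated)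
Conditions: Me3SiOOSiMe3 (1.5 equiv), TMSOTf (0.2 equiv), 2,6-di-tert-butyl-4-methylpyridine (0.1 equiv), CH2Cl2, −78 °C; then MeOH (excess), TsOH (cat.), −78 °C to rt
Reagents that add atoms: bis(trimethylsilyl) peroxide, C[Si](C)(C)OO[Si](C)(C)C; methanol, CO
Why: Proposed new method: Me3Si+ from TMSOTf (aprotic medium, hindered pyridine as proton trap) activates the ring oxygen of the strained enol ether, whose only sp3 C–O bond is the one at the quaternary carbon, and the α-effect nucleophile Me3SiOOSiMe3 attacks that carbon from the rear as the bond breaks, expelling a silyl enol ether and releasing the oxetane strain to give 11; methanolysis then unmasks the β-hydroperoxy ketone 12, whose OOH group adds to the ketone and is ketalised to 13. The closest known reaction types are the Lewis acid-promoted opening of 2,2-disubstituted oxetanes by H2O2 at the tertiary carbon with inversion, the nucleophilic opening of 2-methyleneoxetanes at the sp3 C–O carbon with release of an enolate, and the conversion of β-hydroperoxy ketones into 3-alkoxy-1,2-dioxolanes. The dioxolane closes by 5-exo-trig addition of the hydroperoxide oxygen to the ketone carbonyl, so that the four-membered C–C–C–O ring has become the five-membered C–C–C–O–O ring. C5 is controlled by inversion of the epoxidation-derived (S) centre (stereospecific borderline SN2 displacement), whereas C3 is a ketal carbon formed as both epimers and is planarised again in step 10. The step needs regioselectivity for the quaternary carbon over the enol ether carbon and substitution over ionisation or elimination: the first is secured because without protons the enol ether carbon stays vinylic and can neither be attacked nor cleaved, the second by the concerted, strain-driven displacement with a small excess of a compact peroxide nucleophile at −78 °C.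

Step 9
Reactants: 14 S-ethyl ethanethioate
Product: 15 {[1-(ethylsulfanyl)ethenyl]oxy}(trimethyl)silane
Conditions: LiN(iPr)2, THF, −78 °C; then Me3SiCl
Reagents that add atoms: chlorotrimethylsilane, C[Si](C)(C)Cl
Why: Kinetic enolisation of the thioester and O-silylation of the lithium enolate is the standard preparation of a silyl ketene thioacetal for Mukaiyama-type reactions.

Step 10
Reactants: 13 (5R)-5-(9-{[tert-butyl(diphenyl)silyl]oxy}nonyl)-3-methoxy-3,5-dimethyl-1,2-dioxolane; 15 {[1-(ethylsulfanyl)ethenyl]oxy}(trimethyl)silane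
Product: 16 S-ethyl 2-[(3S,5R)-5-(9-{[tert-butyl(diphenyl)silyl]oxy}nonyl)-3,5-dimethyl-1,2-dioxolan-3-yl]ethanethioate
Conditions: TiCl4, CH2Cl2, −78 °C; chromatographic separation from the C3 epimer
Reagents that add atoms: none
Why: Lewis acid-mediated substitution of a 3-alkoxy-1,2-dioxolane by a silyl ketene thioacetal via a planar peroxycarbenium ion (Mukaiyama-type, known for this class of dioxolanes) forms the quaternary C3 centre by attack on the face syn to the smaller C5 methyl group, that is anti to the long chain, a bias expected to be only modest, so the (3S,5R) isomer is to be separated from its C3 epimer.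

Step 11
Reactants: 16 S-ethyl 2-[(3S,5R)-5-(9-{[tert-butyl(diphenyl)silyl]oxy}nonyl)-3,5-dimethyl-1,2-dioxolan-3-yl]ethanethioate
Product: 17 2-[(3S,5R)-5-(9-{[tert-butyl(diphenyl)silyl]oxy}nonyl)-3,5-dimethyl-1,2-dioxolan-3-yl]acetic acid
Conditions: LiOH, THF/H2O, 0 °C to rt; then 1 M HCl to pH 3
Reagents that add atoms: lithium hydroxide, [Li+].[OH-]
Why: Saponification of the reactive thioester with hydroxide is mild enough for the tetrasubstituted dialkyl peroxide and the silyl ether, and the carboxylate formed cannot be enolised, so C3 is not at risk.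

Step 12
Reactants: 17 2-[(3S,5R)-5-(9-{[tert-butyl(diphenyl)silyl]oxy}nonyl)-3,5-dimethyl-1,2-dioxolan-3-yl]acetic acid
Product: 18 2-[(3S,5R)-5-(9-hydroxynonyl)-3,5-dimethyl-1,2-dioxolan-3-yl]acetic acid
Conditions: HF·pyridine, pyridine/THF, 0 °C to rt
Reagents that add atoms: none
Why: Fluoride-mediated cleavage of the silyl ether (desilylation) under buffered conditions does not touch the peroxide or the acid.

Step 13
Reactants: 18 2-[(3S,5R)-5-(9-hydroxynonyl)-3,5-dimethyl-1,2-dioxolan-3-yl]acetic acid
Product: 19 2-[(3S,5R)-3,5-dimethyl-5-(9-oxononyl)-1,2-dioxolan-3-yl]acetic acid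
Conditions: Dess–Martin periodinane, CH2Cl2, 0 °C to rt
Reagents that add atoms: none
Why: Dess–Martin oxidation of the primary alcohol to the aldehyde is a non-reducing, metal-free oxidation that tolerates the O–O bond and the free acid.

Step 14
Reactants: 20 (2E,4E)-hepta-2,4-dienal
Product: 21 (2E,4E)-hepta-2,4-dien-1-ol
Conditions: NaBH4, MeOH, 0 °C
Reagents that add atoms: none
Why: Borohydride 1,2-reduction of the conjugated aldehyde gives the dienol without touching the diene geometry.

Step 15
Reactants: 21 (2E,4E)-hepta-2,4-dien-1-ol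
Product: 22 (2E,4E)-1-bromohepta-2,4-diene
Conditions: PBr3, Et2O, 0 °C
Reagents that add atoms: phosphorus tribromide, BrP(Br)Br
Why: Conversion of the allylic alcohol into the bromide with PBr3 (substitution via the phosphite ester) keeps the conjugated (E,E)-diene, the primary conjugated bromide also being the thermodynamically favoured allylic isomer.

Step 16
Reactants: 22 (2E,4E)-1-bromohepta-2,4-diene
Product: 23 diethyl [(2E,4E)-hepta-2,4-dien-1-yl]phosphonate
Conditions: P(OEt)3, neat, 120 °C
Reagents that add atoms: triethyl phosphite, CCOP(OCC)OCC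
Why: Michaelis–Arbuzov reaction of the primary allylic bromide with triethyl phosphite gives the dienylphosphonate with retention of the diene geometry.

Step 17
Reactants: 19 2-[(3S,5R)-3,5-dimethyl-5-(9-oxononyl)-1,2-dioxolan-3-yl]acetic acid; 23 diethyl [(2E,4E)-hepta-2,4-dien-1-yl]phosphonate
Product: 24 2-[(3S,5R)-5-[(9E,11E,13E)-hexadeca-9,11,13-trien-1-yl]-3,5-dimethyl-1,2-dioxolan-3-yl]acetic acid
Conditions: 23 (2.5 equiv), LiN(SiMe3)2 (2.5 equiv), THF/DMPU, −78 °C; add 19; −78 °C to rt; then aq. NaH2PO4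
Reagents that add atoms: none
Why: Horner–Wadsworth–Emmons olefination with a dienylphosphonate anion: the first equivalent of base turns the acid into a carboxylate that cannot be enolised (no retro-Michael opening of the peroxide), and collapse of the more stable anti adduct should favour the new (E)-alkene while the two existing E double bonds are carried over unchanged.

**Compound list**

1 | undec-10-yn-1-ol | C#CCCCCCCCCCO | starting material
2 | tert-butyl(diphenyl)(undec-10-yn-1-yloxy)silane | C#CCCCCCCCCCO[Si](c1ccccc1)(c1ccccc1)C(C)(C)C | intermediate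
3 | dimethyl[(1E)-11-{[tert-butyl(diphenyl)silyl]oxy}-2-methylundec-1-en-1-yl]alumane | C[Al](C)/C=C(\C)CCCCCCCCCO[Si](c1ccccc1)(c1ccccc1)C(C)(C)C | intermediate
4 | lithium butyl(dimethyl)[(1E)-11-{[tert-butyl(diphenyl)silyl]oxy}-2-methylundec-1-en-1-yl]aluminate | [Li+].CCCC[Al-](C)(C)/C=C(\C)CCCCCCCCCO[Si](c1ccccc1)(c1ccccc1)C(C)(C)C | intermediate
5 | (2E)-12-{[tert-butyl(diphenyl)silyl]oxy}-3-methyldodec-2-en-1-ol | OC/C=C(\C)CCCCCCCCCO[Si](c1ccccc1)(c1ccccc1)C(C)(C)C | intermediate
6 | [(2S,3S)-3-(9-{[tert-butyl(diphenyl)silyl]oxy}nonyl)-3-methyloxiran-2-yl]methanol | CC(C)(C)[Si](c2ccccc2)(c3ccccc3)OCCCCCCCCC[C@@]1(C)[C@H](CO)O1 | intermediate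
7 | (3S)-12-{[tert-butyl(diphenyl)silyl]oxy}-3-methyldodecane-1,3-diol | CC(C)(C)[Si](c2ccccc2)(c3ccccc3)OCCCCCCCCC[C@@](O)(C)CCO | intermediate
8 | (3S)-12-{[tert-butyl(diphenyl)silyl]oxy}-3-hydroxy-3-methyldodecanoic acid | CC(C)(C)[Si](c2ccccc2)(c3ccccc3)OCCCCCCCCC[C@@](O)(C)CC(=O)O | intermediate
9 | (4S)-4-(9-{[tert-butyl(diphenyl)silyl]oxy}nonyl)-4-methyloxetan-2-one | CC(C)(C)[Si](c2ccccc2)(c3ccccc3)OCCCCCCCCC[C@@]1(C)CC(=O)O1 | intermediate
10 | (2S)-2-(9-{[tert-butyl(diphenyl)silyl]oxy}nonyl)-2-methyl-4-methylideneoxetane | CC(C)(C)[Si](c2ccccc2)(c3ccccc3)OCCCCCCCCC[C@@]1(C)CC(=C)O1 | intermediate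
11 | tert-butyl(diphenyl){[(10R)-10-methyl-12-[(trimethylsilyl)oxy]-10-[(trimethylsilyl)peroxy]tridec-12-en-1-yl]oxy}silane | CC(C)(C)[Si](c2ccccc2)(c3ccccc3)OCCCCCCCCC[C@](OO[Si](C)(C)C)(C)CC(=C)O[Si](C)(C)C | intermediate
12 | (4R)-13-{[tert-butyl(diphenyl)silyl]oxy}-4-hydroperoxy-4-methyltridecan-2-one | CC(C)(C)[Si](c2ccccc2)(c3ccccc3)OCCCCCCCCC[C@](OO)(C)CC(C)=O | intermediate
13 | (5R)-5-(9-{[tert-butyl(diphenyl)silyl]oxy}nonyl)-3-methoxy-3,5-dimethyl-1,2-dioxolane (both C3 epimers) | CC(C)(C)[Si](c2ccccc2)(c3ccccc3)OCCCCCCCCC[C@]1(C)CC(C)(OC)OO1 | intermediate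
14 | S-ethyl ethanethioate | CC(=O)SCC | starting material
15 | {[1-(ethylsulfanyl)ethenyl]oxy}(trimethyl)silane | C=C(SCC)O[Si](C)(C)C | intermediate
16 | S-ethyl 2-[(3S,5R)-5-(9-{[tert-butyl(diphenyl)silyl]oxy}nonyl)-3,5-dimethyl-1,2-dioxolan-3-yl]ethanethioate | CC(C)(C)[Si](c2ccccc2)(c3ccccc3)OCCCCCCCCC[C@]1(C)C[C@@](C)(CC(=O)SCC)OO1 | intermediate
17 | 2-[(3S,5R)-5-(9-{[tert-butyl(diphenyl)silyl]oxy}nonyl)-3,5-dimethyl-1,2-dioxolan-3-yl]acetic acid | CC(C)(C)[Si](c2ccccc2)(c3ccccc3)OCCCCCCCCC[C@]1(C)C[C@@](C)(CC(=O)O)OO1 | intermediate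
18 | 2-[(3S,5R)-5-(9-hydroxynonyl)-3,5-dimethyl-1,2-dioxolan-3-yl]acetic acid | OCCCCCCCCC[C@]1(C)C[C@@](C)(CC(=O)O)OO1 | intermediate
19 | 2-[(3S,5R)-3,5-dimethyl-5-(9-oxononyl)-1,2-dioxolan-3-yl]acetic acid | O=CCCCCCCCC[C@]1(C)C[C@@](C)(CC(=O)O)OO1 | intermediate
20 | (2E,4E)-hepta-2,4-dienal | CC/C=C/C=C/C=O | starting material
21 | (2E,4E)-hepta-2,4-dien-1-ol | CC/C=C/C=C/CO | intermediate
22 | (2E,4E)-1-bromohepta-2,4-diene | CC/C=C/C=C/CBr | intermediate
23 | diethyl [(2E,4E)-hepta-2,4-dien-1-yl]phosphonate | CC/C=C/C=C/CP(=O)(OCC)OCC | intermediate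
24 | 2-[(3S,5R)-5-[(9E,11E,13E)-hexadeca-9,11,13-trien-1-yl]-3,5-dimethyl-1,2-dioxolan-3-yl]acetic acid | CC/C=C/C=C/C=C/CCCCCCCC[C@]1(C)C[C@@](C)(CC(=O)O)OO1 | target

**Summary**

Total step count: 17. Longest linear sequence: 13 steps (steps 1–8, 10–13 and 17, from 1).

Steps most likely to fail:

1. Step 8 (the step proposed as new chemistry). What may go wrong: ionisation of the silyl-activated oxetane to a free tertiary cation, with loss of configuration at C5 and elimination, or oxidation and oligomerisation of the enol ether instead of substitution. The fallback uses known chemistry with the same stereochemical logic; it sets out from 10 and comes back at 13. Mild hydrolysis of the enol ether of 10 (PPTS, wet THF) should give the β-hydroxy ketone F1, and NaBH4 the diol F2. MsCl/Et3N should sulfonylate only the secondary hydroxyl to the mesylate F3, and KOtBu should close the oxetane F4. Ethereal H2O2 with TMSOTf should open F4 at the tertiary carbon with inversion to the hydroperoxy alcohol F5. 2-Methoxypropene/PPTS masks the hydroperoxide as the perketal F6, Dess–Martin oxidation gives the ketone F7, and MeOH/TsOH unmasks the hydroperoxide, which closes and is ketalised to 13.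

2. Step 10. What may go wrong: poor facial selectivity in the attack on the planar peroxycarbenium ion, because the methyl group and the n-alkyl chain at C5 differ little in size, together with Lewis acid-induced fragmentation of the peroxide. The fallback sets out from 13 and comes back at 17. A Sakurai-type substitution with allyltrimethylsilane and SnCl4 should give the 3-allyl dioxolane F8, whose C3 epimers are separated at this unpolar stage. Ozonolysis with Me2S work-up gives the aldehyde F9, and Pinnick oxidation (NaClO2, NaH2PO4, 2-methylbut-2-ene) gives 17.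

3. Step 17. What may go wrong: incomplete E-selectivity at the new C9'=C10' double bond, γ-attack of the ambident dienyl anion and slow collapse of the β-oxido phosphonate. The fallback sets out from 22 and 19 and comes back at 24. PPh3 converts 22 into the phosphonium salt F10. Its ylide (NaN(SiMe3)2, two equivalents because of the free acid) should react with 19 in a Wittig reaction to give mainly the (9Z) triene acid F11, and catalytic I2 in daylight should isomerise F11 to the all-E acid 24.

Further compounds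
F1 | step 8 | (4S)-13-{[tert-butyl(diphenyl)silyl]oxy}-4-hydroxy-4-methyltridecan-2-one | CC(C)(C)[Si](c2ccccc2)(c3ccccc3)OCCCCCCCCC[C@@](O)(C)CC(C)=O
F2 | step 8 | (4S)-13-{[tert-butyl(diphenyl)silyl]oxy}-4-methyltridecane-2,4-diol (both C2 epimers) | CC(C)(C)[Si](c2ccccc2)(c3ccccc3)OCCCCCCCCC[C@@](O)(C)CC(C)O
F3 | step 8 | (4S)-13-{[tert-butyl(diphenyl)silyl]oxy}-4-hydroxy-4-methyltridecan-2-yl methanesulfonate (both C2 epimers) | CC(C)(C)[Si](c2ccccc2)(c3ccccc3)OCCCCCCCCC[C@@](O)(C)CC(C)OS(C)(=O)=O
F4 | step 8 | (2S)-2-(9-{[tert-butyl(diphenyl)silyl]oxy}nonyl)-2,4-dimethyloxetane (both C4 epimers) | CC(C)(C)[Si](c2ccccc2)(c3ccccc3)OCCCCCCCCC[C@@]1(C)CC(C)O1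
F5 | step 8 | (4R)-13-{[tert-butyl(diphenyl)silyl]oxy}-4-hydroperoxy-4-methyltridecan-2-ol (both C2 epimers) | CC(C)(C)[Si](c2ccccc2)(c3ccccc3)OCCCCCCCCC[C@](OO)(C)CC(C)O
F6 | step 8 | (4R)-13-{[tert-butyl(diphenyl)silyl]oxy}-4-[(2-methoxypropan-2-yl)peroxy]-4-methyltridecan-2-ol (both C2 epimers) | CC(C)(C)[Si](c2ccccc2)(c3ccccc3)OCCCCCCCCC[C@](OOC(C)(C)OC)(C)CC(C)O
F7 | step 8 | (4R)-13-{[tert-butyl(diphenyl)silyl]oxy}-4-[(2-methoxypropan-2-yl)peroxy]-4-methyltridecan-2-one | CC(C)(C)[Si](c2ccccc2)(c3ccccc3)OCCCCCCCCC[C@](OOC(C)(C)OC)(C)CC(C)=O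
F8 | step 10 | (3R,5R)-5-(9-{[tert-butyl(diphenyl)silyl]oxy}nonyl)-3,5-dimethyl-3-(prop-2-en-1-yl)-1,2-dioxolane | CC(C)(C)[Si](c2ccccc2)(c3ccccc3)OCCCCCCCCC[C@]1(C)C[C@@](C)(CC=C)OO1
F9 | step 10 | 2-[(3S,5R)-5-(9-{[tert-butyl(diphenyl)silyl]oxy}nonyl)-3,5-dimethyl-1,2-dioxolan-3-yl]acetaldehyde | CC(C)(C)[Si](c2ccccc2)(c3ccccc3)OCCCCCCCCC[C@]1(C)C[C@@](C)(CC=O)OO1
F10 | step 17 | [(2E,4E)-hepta-2,4-dien-1-yl](triphenyl)phosphonium bromide | [Br-].CC/C=C/C=C/C[P+](c1ccccc1)(c1ccccc1)c1ccccc1
F11 | step 17 | 2-[(3S,5R)-5-[(9Z,11E,13E)-hexadeca-9,11,13-trien-1-yl]-3,5-dimethyl-1,2-dioxolan-3-yl]acetic acid | CC/C=C/C=C/C=C\CCCCCCCC[C@]1(C)C[C@@](C)(CC(=O)O)OO1
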